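All runs come from a simulation with made-up constants, and the scatter is random.

Take one unit for everything, the solid substrate charged, so that a percent in a reading and an equivalent in a charge can be subtracted from each other.

all flasks: solid substrate 0.038 M
- red: reagent 0.90 equiv; second substrate 0.50 equiv; the very flask that is asked about, followed so far
- blue: reagent 0.90 equiv; second substrate 0.75 equiv; run made earlier
- flask: reagent 0.900 equiv; second substrate 0.500 equiv; time 8.0 d

| run | time / h | target / % | solid substrate / % |
|---|---|---|---|
| red | 20.0 | 46 | 26 |
| red | 60.0 | 48 | 13 |
| red | 96.0 | 46 | 19 |
| red | 144 | 49 | 15 |
| blue | 1.00 | 2 | 94 |
| blue | 2.00 | 10 | 89 |
| blue | 5.00 | 22 | 74 |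
| blue | 12.0 | 35 | 49 |

(readings scatter by 2 percentage points)

- epsilon: at 8.0 d take out 90 % of the target then present, then wait 15 d
- theta: at 8.0 d add reagent, 50.0 % of the amount charged, then wait 15 d
- beta: change nothing and wait 15 d more

- solid substrate is a solid; its amount is given per volume of the solution
- what is taken out of target is counted as made
- at the start none of the solid substrate is in solution
- additions bring no volume worth counting

- target, in percent of the solid substrate first charged, at 8.0 d
- what to do for the largest gain in target; "none" if nothing gains more than 2 percentage points (epsilon / theta / beta / none)
- target present, with what was taken out counted in, in percent of the solid substrate first charged, after epsilon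
- target present, with what was taken out counted in, in percent of the solid substrate first charged, after theta

In the red run the target reads level from 20.0 h to 144 h, so average its readings:

P = mean target = 47.2 %

The last reading leaves 36.0 % of the charge neither target nor solid, so I take it as dissolved and unused. Material is at hand, yet target stands still. Suppose, then, that reagent is the limiting reagent and that second substrate competes for it. Divide the rate of target formation by the rate of reagent loss and time drops out; summed over the run, this gives s, the reagent share, target made per reagent spent:

s = P / reagent charged = 0.525

Second substrate then took R, and L of it remains:

R = 0.428 equiv
L = 0.0725 equiv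

Theta brings A = 0.450 equiv. If second substrate takes L first, I reckon target at

P + A − L = 85.0 %

and 52.8 % of the charge is not target, more than A. Epsilon and beta bring no reagent, so I reckon P for each and for the flask at 8.0 d, and I commit to theta.

The weak link is the supposition itself: were second substrate a partner of target, 0.500 equiv would be a ceiling. But P lies 2.8 percentage points below that ceiling, and the mean is good to 1 point, so the shortfall is larger than its error while material stood by. I keep reagent.

The forecast differs from this reckoning: it gives 48 % at 8.0 d, best none, 49 % after epsilon and 48.5 % after theta, holding that “Removing target or adding reagent cannot get past the second substrate limit”.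

The flask gives 46.0 %, best theta, 46.0 % after epsilon and 89.5 % after theta.

    starting material + reagent → target (k = 2.90 M⁻¹ min⁻¹)
    second substrate + reagent → second product (k = 0.280 M⁻¹ min⁻¹)
    solid substrate ⇌ starting material, rate k3*(cs3 - [starting material]) while solid is left; crystals form when [starting material] > cs3 (solubility = 14.0 mM, k = 0.00240 min⁻¹)

In this flask second substrate and starting material both consumed reagent, half of their turnovers up to the asked time done by 1.21 h and 5.03 h, and by 19.2 h reagent stood at 0 % with target at 46.0 %. Solid substrate went on dissolving to 17.1 % by 96.0 h, and starting material stood at 36.8 % at 192 h. In this flask s comes to 0.512, and theta gained 0.967 equivalents of target per equivalent of reagent added. The neighbour flask charged with 0.230 equiv of reagent, for which s gives 12.1 %, holds 10.9 % of target.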